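Retrosynthetic cuts, in order: O1–C2 of ring C (oxa-Michael); C4a–C8a of ring A (Claisen, leading back to a 2-pyranone); methine–C8 (Michael; C8 is pyranone C3); the methine=dienone carbon bond (Knoevenagel); and the CH2–CO bond of the cinnamoyl side chain (dianion acylation).
Enabling feature: ring A is a hexasubstituted phloroglucinol (C4a acyl, C5 OH, C6 Me, C7 OH, C8 alkyl, C8a O). Its alternating oxygen pattern is that of a cinnamoyl tetraketide folded in the Claisen sense. A 3,5,6-trisubstituted 4-hydroxy-2-pyranone holds the same chain in a stable, C3-nucleophilic form.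
Forward order: dienone ring (alkylative dearomatisation with the OMe group already in place, deacetylation, isobutylidene); pyranone side chain; union of the two halves at the methine; pyranone to ring A; ring C last.
Stereochemistry: the methine comes from a squaramide-catalysed Michael addition and C2 from a thiourea-catalysed oxa-Michael closure. Both are catalyst-controlled, so removing the minor diastereomer after ring closure should also raise the enantiomeric purity.
Regiochemistry of ring C: the two hydroxyls beside the cinnamoyl group are told apart by silylating the less hindered one (next to the methyl group) before closure.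
Key step: step 6

Assumption: the sense of induction of the two cinchona catalysts cannot be predicted safely for these substrates, so the quinine-derived squaramide is written in step 5 (its quinidine-derived pseudo-enantiomer serves if the opposite sense is found), the thiourea of step 8 is taken to be the one that delivers 20, and the configuration is to be secured at 15 and 20 by X-ray or ECD.
Assumption: the transient silyl enol ether in 18 is drawn on the oxygen next to the gem-dimethyl carbon; the tautomeric site would behave alike and gives the same 19.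
Remark: the methine is (S) in 15 and (R) from 16 onward with unchanged spatial arrangement, because pyranone C3 (bearing the lactone carbonyl) outranks the dienone carbon in the CIP order whereas the chain carbon or arene carbon that replaces it does not.
Remark: compounds 1 and 11 are taken as catalogue compounds, and all β-dicarbonyl units are drawn in one tautomeric form.

Step 1
Reactants: 1 2',6'-dihydroxy-4'-methoxyacetophenone
Product: 4 2-acetyl-3-hydroxy-5-methoxy-4,4,6-trimethylcyclohexa-2,5-dien-1-one, via 3'-methyl ketone 2 (not isolated), via 3',5'-dimethyl ketone 3 (not isolated)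
Conditions: MeI (3.5 equiv), NaOMe (3.5 equiv), MeOH, reflux; then 1 M HCl
Reagents that add atoms: iodomethane, CI
Why: Exhaustive C-methylation of an acylphloroglucinol phenolate in methanol (alkylative dearomatisation) fills both free ring positions and then quaternises one of the two equivalent methyl-bearing carbons of symmetrical 3, and because the OMe group is already present it ends up between C(Me) and CMe2 as a vinylogous ester, which leaves no further enolisable ring CH and so stops the methylation at the trimethyl stage.

Step 2
Reactants: 4 2-acetyl-3-hydroxy-5-methoxy-4,4,6-trimethylcyclohexa-2,5-dien-1-one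
Product: 7 5-methoxy-4,6,6-trimethylcyclohex-4-ene-1,3-dione, via bromo triketone 5 (not isolated), via bromo dione 6 (not isolated)
Conditions: NBS (1.05 equiv), NaOAc (cat), MeOH, 0 °C to rt; then aq Na2SO3, AcOH, rt
Reagents that add atoms: none
Why: Bromination at the central carbon makes the triketone non-enolisable, so methanol removes the unhindered acetyl group by a retro-Claisen (haloform-type) deacylation under conditions in which exchange at the vinylogous methyl ester is degenerate, unlike the hot mineral acid usually needed for such deacylations, and sulfite then reduces the electrophilic bromine of the 2-bromo-1,3-dione.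

Step 3
Reactants: 7 5-methoxy-4,6,6-trimethylcyclohex-4-ene-1,3-dione; 8 isobutyraldehyde
Product: 10 5-methoxy-4,6,6-trimethyl-2-(2-methylpropylidene)cyclohex-4-ene-1,3-dione (E/Z mixture), via Mannich base 9 (not isolated)
Conditions: piperidine (1.05 equiv), CH2Cl2, 0 °C to rt; then 1 M HCl, CH2Cl2, rt; used at once
Reagents that add atoms: none
Why: This is a Knoevenagel condensation run in two stages, in which dione, aldehyde and piperidine first give the Mannich base, which cannot take up a second dione, and aqueous acid then eliminates piperidine to release the alkylidene dione free of any achiral base that could later drive a racemic background addition.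

Step 4
Reactants: 11 4-hydroxy-5,6-dimethyl-2H-pyran-2-one; 12 (E)-N-methoxy-N-methylcinnamamide
Product: 14 4-hydroxy-5-methyl-6-[(E)-2-oxo-4-phenylbut-3-en-1-yl]-2H-pyran-2-one, via dilithio dianion 13 (not isolated)
Conditions: LiN(iPr)2 (2.3 equiv), THF–DMPU, −78 to −30 °C; 12, −78 to 0 °C; 1 M HCl
Reagents that add atoms: none
Why: Two equivalents of base remove the 4-OH proton and then a proton of the C6 methyl group, the only methyl conjugated with the ring carbonyl system, and this terminal carbanion undergoes a Claisen-type acylation with the N-methoxy-N-methylamide, whose lithium-chelated tetrahedral adduct favours 1,2- over 1,4-attack and survives until the quench, so that neither over-addition nor proton transfer from the more acidic product can intervene.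

Step 5
Reactants: 10 5-methoxy-4,6,6-trimethyl-2-(2-methylpropylidene)cyclohex-4-ene-1,3-dione; 14 4-hydroxy-5-methyl-6-[(E)-2-oxo-4-phenylbut-3-en-1-yl]-2H-pyran-2-one
Product: 15 4-hydroxy-3-[(1S)-1-(2-hydroxy-4-methoxy-3,3,5-trimethyl-6-oxocyclohexa-1,4-dien-1-yl)-2-methylpropyl]-5-methyl-6-[(E)-2-oxo-4-phenylbut-3-en-1-yl]-2H-pyran-2-one
Conditions: quinine-derived 3,5-(CF3)2C6H3 squaramide (10 mol %), 10 (1.2 equiv), toluene–CH2Cl2, −40 °C; cold 0.5 M HCl wash
Reagents that add atoms: none
Why: In this bifunctional squaramide-catalysed Michael addition the quinuclidine deprotonates the most acidic site of 14 (the 4-OH, so that C3 and not the side-chain CH2 is the nucleophile), the squaramide NH groups bind the dione carbonyls of 10, which is far more electrophilic than the styryl ketone of 14, the catalyst pocket exposes one face of the trigonal CH(iPr) carbon and thereby sets the methine, and low temperature with prompt acid removal of the amine keeps the adduct out of the half-neutralised state from which retro-Michael racemisation is fastest.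

Step 6
Reactants: 15 4-hydroxy-3-[(1S)-1-(2-hydroxy-4-methoxy-3,3,5-trimethyl-6-oxocyclohexa-1,4-dien-1-yl)-2-methylpropyl]-5-methyl-6-[(E)-2-oxo-4-phenylbut-3-en-1-yl]-2H-pyran-2-one
Product: 17 (E)-1-{2,4,6-trihydroxy-3-[(1R)-1-(2-hydroxy-4-methoxy-3,3,5-trimethyl-6-oxocyclohexa-1,4-dien-1-yl)-2-methylpropyl]-5-methylphenyl}-3-phenylprop-2-en-1-one, via triketo ester 16 (not isolated)
Conditions: 15 added to Mg(OMe)2 (10 equiv), MeOH, Ar, reflux; poured into cold 1 M HCl, EtOAc; crude used at once
Reagents that add atoms: none
Why: Added to a large excess of Mg(OMe)2, 15 passes at once into its magnesium bis-enolate, magnesium-bound methoxide opens the lactone carbonyl to the chelated triketo ester 16, the CH2 between the two side-chain ketones attacks the ester carbonyl, methoxide leaves and the cyclohexanetrione enolises to the arene, so that pyranone C3, C4, C5 and the lactone carbon become C3' (alkyl), C4' (OH), C5' (Me) and C2' (OH) and the new C1'–C2' bond is C4a–C8a of the flavanone. The closest known reaction type is the Mg(OMe)2-induced recyclisation of 6-(2-oxoalkyl)-4-hydroxy-2-pyranones to acylphloroglucinols, the Claisen mode of tetraketide folding. The carbocycle closes 6-exo-trig, an enolate carbon adding to an ester C=O that lies outside the forming ring. No stereocentre is created, and the methine should persist because retro-Michael cleavage needs one half as an enolate and the other as its C-protonated keto tautomer, a pairing that is absent once both acidic halves are fully deprotonated, while in 16 the departing β-keto ester enolate would be far more basic than the dienone enolate that has to expel it. The step needs Claisen over aldol closure, which the substrate secures because the aldol mode would use the carbon that carries the methine substituent and could never aromatise, so that it, like methoxide or enolate additions to the styryl ketone, is reversible and drains into the irreversible aromatisation, with magnesium chelation of the tricarbonyl array favouring C-acylation. Methoxide is the matched base since exchange at the dienone vinylogous methyl ester is degenerate, and the strongly basic medium holds the product as the open chalcone polyanion until the cold acid quench.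

Step 7
Reactants: 17 (E)-1-{2,4,6-trihydroxy-3-[(1R)-1-(2-hydroxy-4-methoxy-3,3,5-trimethyl-6-oxocyclohexa-1,4-dien-1-yl)-2-methylpropyl]-5-methylphenyl}-3-phenylprop-2-en-1-one
Product: 19 4',6'-bis(tert-butyldimethylsilyl) ether of 17 (2'-OH and dienone enol free, methine R), via tris-silyl ether 18 (not isolated)
Conditions: TBSOTf (3.3 equiv), 2,6-lutidine (4 equiv), CH2Cl2, −78 °C; then 10 % aq citric acid–THF, 0 °C
Reagents that add atoms: tert-butyldimethylsilyl triflate, CC(C)(C)[Si](C)(C)OS(=O)(=O)C(F)(F)F
Why: Silylation of polyhydroxyaryl ketones characteristically stops at the last carbonyl-chelated ortho hydroxyl, and of the two ortho hydroxyls the one beside the methyl group is far more accessible than the one wedged between the carbonyl and the CH(iPr)(dienone) group, so the steric bias that would misdirect an unblocked ring closure places the blocking group correctly, while the low temperature and hindered base suppress premature cyclisation and the labile vinylogous silyl ester on the dienone is hydrolysed in the work-up.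

Step 8
Reactants: 19 4',6'-bis(tert-butyldimethylsilyl) ether of 17
Product: 20 (2S)-5,7-bis(tert-butyldimethylsilyloxy)-8-[(1R)-1-(2-hydroxy-4-methoxy-3,3,5-trimethyl-6-oxocyclohexa-1,4-dien-1-yl)-2-methylpropyl]-6-methyl-2-phenylchroman-4-one
Conditions: quinidine- or quinine-derived 3,5-(CF3)2C6H3 thiourea (20 mol %, the pseudo-enantiomer that gives the required C2 configuration), toluene, 0 °C to rt; SiO2 chromatography
Reagents that add atoms: none
Why: In this cinchona-thiourea-catalysed intramolecular oxa-Michael addition of a 2'-hydroxychalcone (6-endo-trig) only the hydroxyl beside the methine-bearing carbon is free, so O1 can form only at C8a next to C8, the thiourea binds the ketone while the quinuclidine, ion-paired with the acidic dienone enol that sits next to the reacting hydroxyl, relays the proton and selects the alkene face that gives (2S), and any C2 epimer is a diastereomer that is removed on silica and can be re-equilibrated with the regiochemistry still locked.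

Step 9
Reactants: 20 (2S)-5,7-bis(tert-butyldimethylsilyloxy)-8-[(1R)-1-(2-hydroxy-4-methoxy-3,3,5-trimethyl-6-oxocyclohexa-1,4-dien-1-yl)-2-methylpropyl]-6-methyl-2-phenylchroman-4-one
Product: 21 (2S)-5,7-dihydroxy-8-[(1R)-1-(2-hydroxy-4-methoxy-3,3,5-trimethyl-6-oxocyclohexa-1,4-dien-1-yl)-2-methylpropyl]-6-methyl-2-phenylchroman-4-one (CNP0320113.1)
Conditions: 3HF·Et3N, THF–MeCN, 0 °C to rt
Reagents that add atoms: none
Why: Fluoride-induced cleavage of the aryl silyl ethers with the mildly acidic 3HF·Et3N avoids the phenoxide conditions under which a 5-hydroxyflavanone reopens to its chalcone, so neither C2, nor the ring C regiochemistry, nor the methine should be disturbed.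

Compound list
1 | 2',6'-dihydroxy-4'-methoxyacetophenone | CC(=O)c1c(O)cc(OC)cc1O | starting material
2 | 2',6'-dihydroxy-4'-methoxy-3'-methylacetophenone | CC(=O)c1c(O)cc(OC)c(C)c1O | intermediate
3 | 2',6'-dihydroxy-4'-methoxy-3',5'-dimethylacetophenone | CC(=O)c1c(O)c(C)c(OC)c(C)c1O | intermediate
4 | 2-acetyl-3-hydroxy-5-methoxy-4,4,6-trimethylcyclohexa-2,5-dien-1-one | CC(=O)C1=C(O)C(C)(C)C(OC)=C(C)C1=O | intermediate
5 | 2-acetyl-2-bromo-5-methoxy-4,6,6-trimethylcyclohex-4-ene-1,3-dione (racemic) | CC(=O)C1(Br)C(=O)C(C)=C(OC)C(C)(C)C1=O | intermediate
6 | 2-bromo-3-hydroxy-5-methoxy-4,4,6-trimethylcyclohexa-2,5-dien-1-one | COC1=C(C)C(=O)C(Br)=C(O)C1(C)C | intermediate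
7 | 5-methoxy-4,6,6-trimethylcyclohex-4-ene-1,3-dione | COC1=C(C)C(=O)CC(=O)C1(C)C | intermediate
8 | isobutyraldehyde | CC(C)C=O | starting material
9 | 3-hydroxy-5-methoxy-4,4,6-trimethyl-2-[2-methyl-1-(piperidin-1-yl)propyl]cyclohexa-2,5-dien-1-one (racemic) | COC1=C(C)C(=O)C(C(C(C)C)N2CCCCC2)=C(O)C1(C)C | intermediate
10 | 5-methoxy-4,6,6-trimethyl-2-(2-methylpropylidene)cyclohex-4-ene-1,3-dione (E/Z mixture) | COC1=C(C)C(=O)C(=CC(C)C)C(=O)C1(C)C | intermediate
11 | 4-hydroxy-5,6-dimethyl-2H-pyran-2-one | CC1=C(C)OC(=O)C=C1O | starting material
12 | (E)-N-methoxy-N-methylcinnamamide | CON(C)C(=O)/C=C/c1ccccc1 | starting material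
13 | dilithio dianion of 11 (4-oxide, C6 CH2 carbanion) | [Li+].[Li+].[CH2-]C1=C(C)C([O-])=CC(=O)O1 | intermediate
14 | 4-hydroxy-5-methyl-6-[(E)-2-oxo-4-phenylbut-3-en-1-yl]-2H-pyran-2-one | O=C1C=C(O)C(C)=C(CC(=O)/C=C/c2ccccc2)O1 | intermediate
15 | 4-hydroxy-3-[(1S)-1-(2-hydroxy-4-methoxy-3,3,5-trimethyl-6-oxocyclohexa-1,4-dien-1-yl)-2-methylpropyl]-5-methyl-6-[(E)-2-oxo-4-phenylbut-3-en-1-yl]-2H-pyran-2-one | COC1=C(C)C(=O)C([C@@H](C2=C(O)C(C)=C(CC(=O)/C=C/c3ccccc3)OC2=O)C(C)C)=C(O)C1(C)C | intermediate
16 | methyl (E)-2-[(1R)-1-(2-hydroxy-4-methoxy-3,3,5-trimethyl-6-oxocyclohexa-1,4-dien-1-yl)-2-methylpropyl]-4-methyl-3,5,7-trioxo-9-phenylnon-8-enoate (magnesium chelate, C2 and C4 undefined) | COC1=C(C)C(=O)C([C@@H](C(C(=O)OC)C(=O)C(C)C(=O)CC(=O)/C=C/c2ccccc2)C(C)C)=C(O)C1(C)C | intermediate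
17 | (E)-1-{2,4,6-trihydroxy-3-[(1R)-1-(2-hydroxy-4-methoxy-3,3,5-trimethyl-6-oxocyclohexa-1,4-dien-1-yl)-2-methylpropyl]-5-methylphenyl}-3-phenylprop-2-en-1-one | COC1=C(C)C(=O)C([C@@H](c2c(O)c(C)c(O)c(C(=O)/C=C/c3ccccc3)c2O)C(C)C)=C(O)C1(C)C | intermediate
18 | 4',6'-bis-O-TBS, dienone-O-TBS tris-silyl ether of 17 | COC1=C(C)C(=O)C([C@@H](c2c(O[Si](C)(C)C(C)(C)C)c(C)c(O[Si](C)(C)C(C)(C)C)c(C(=O)/C=C/c3ccccc3)c2O)C(C)C)=C(O[Si](C)(C)C(C)(C)C)C1(C)C | intermediate
19 | 4',6'-bis(tert-butyldimethylsilyl) ether of 17 (2'-OH and dienone enol free) | COC1=C(C)C(=O)C([C@@H](c2c(O[Si](C)(C)C(C)(C)C)c(C)c(O[Si](C)(C)C(C)(C)C)c(C(=O)/C=C/c3ccccc3)c2O)C(C)C)=C(O)C1(C)C | intermediate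
20 | (2S)-5,7-bis(tert-butyldimethylsilyloxy)-8-[(1R)-1-(2-hydroxy-4-methoxy-3,3,5-trimethyl-6-oxocyclohexa-1,4-dien-1-yl)-2-methylpropyl]-6-methyl-2-phenylchroman-4-one | COC1=C(C)C(=O)C([C@@H](c2c(O[Si](C)(C)C(C)(C)C)c(C)c(O[Si](C)(C)C(C)(C)C)c3c2O[C@H](c2ccccc2)CC3=O)C(C)C)=C(O)C1(C)C | intermediate
21 | (2S)-5,7-dihydroxy-8-[(1R)-1-(2-hydroxy-4-methoxy-3,3,5-trimethyl-6-oxocyclohexa-1,4-dien-1-yl)-2-methylpropyl]-6-methyl-2-phenylchroman-4-one | COC1=C(C)C(=O)C([C@@H](c2c(O)c(C)c(O)c3c2O[C@H](c2ccccc2)CC3=O)C(C)C)=C(O)C1(C)C | target

Total step count: 9.
Longest linear sequence: 8 steps (1 → 4 → 7 → 10 → 15 → 17 → 19 → 20 → 21). The pyranone branch (11 → 14) joins at step 5.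

Steps most likely to fail

Step 6. The lactone carbonyl sits next to the branched C3 substituent and belongs to an anionic ring, so opening may be sluggish. Prolonged heating could then allow fragment scrambling or loss of the methine configuration by retro-Michael cleavage at the open-chain stage. The fallback sets out from 14 and 10 and comes back at 17. The ring transformation is carried out before the union: 14, which has no C3 substituent and is therefore closest to the documented cases, is recyclised with Mg(OMe)2 in methanol to (E)-2',4',6'-trihydroxy-3'-methylchalcone F1. The single free ring carbon of F1 is then joined at once to 10 by a Friedel–Crafts-type Michael addition under a chiral bifunctional cinchona catalyst. This is the established way of uniting acylphloroglucinols with isobutylidene β-diketones, and it gives 17 directly.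

Step 5. Facial selectivity on the isobutylidene carbon may be poor, or the adduct may erode by reversible addition while amine is present. The fallback sets out from 10 and 14 and comes back at 15. The union is run without asymmetric induction (catalytic Et3N, CH2Cl2) to give racemic adduct F2. This is resolved by preparative chromatography on a chiral stationary phase to give 15. The unwanted (1R) enantiomer F3 is deliberately racemised by warming with a catalytic amine (retro-Michael and re-addition) and recycled.

Step 7. Silylation may fail to distinguish the two ortho hydroxyls, or ring closure may outrun silylation. The fallback sets out from 17 and comes back at 21. The blocking group is abandoned and 17 is closed under equilibrating conditions (NaOAc, EtOH, warm). Target 21 is then separated by chromatography from its diastereomer, the (2R) epimer F4, and from its constitutional isomer, the 6-alkyl-8-methyl flavanone F5. F4 and F5 are reopened with cold aqueous KOH to the common chalcone 17 and cycled again.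

Further compounds
F1 | step 6 | (E)-2',4',6'-trihydroxy-3'-methylchalcone | O=C(/C=C/c1ccccc1)c1c(O)cc(O)c(C)c1O
F2 | step 5 | racemic form of 15 | COC1=C(C)C(=O)C(C(C2=C(O)C(C)=C(CC(=O)/C=C/c3ccccc3)OC2=O)C(C)C)=C(O)C1(C)C
F3 | step 5 | (1R) enantiomer of 15 | COC1=C(C)C(=O)C([C@H](C2=C(O)C(C)=C(CC(=O)/C=C/c3ccccc3)OC2=O)C(C)C)=C(O)C1(C)C
F4 | step 7 | (2R) epimer of 21 (methine R) | COC1=C(C)C(=O)C([C@@H](c2c(O)c(C)c(O)c3c2O[C@@H](c2ccccc2)CC3=O)C(C)C)=C(O)C1(C)C
F5 | step 7 | 5,7-dihydroxy-6-[(1R)-1-(2-hydroxy-4-methoxy-3,3,5-trimethyl-6-oxocyclohexa-1,4-dien-1-yl)-2-methylpropyl]-8-methyl-2-phenylchroman-4-one (both C2 epimers) | COC1=C(C)C(=O)C([C@@H](c2c(O)c(C)c3OC(c4ccccc4)CC(=O)c3c2O)C(C)C)=C(O)C1(C)C
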